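Reagent is the quantity to follow in these four set-ups, and its disappearance is read here from the spring and summer runs.

| flask | substrate | reagent | free catalyst | remark | time |
|---|---|---|---|---|---|
| spring | 2 M | 1.9 M | 200 mM | run made earlier |  |
| summer | 2 M | 1.9 M | 400 mM | run made earlier |  |
| eta | 2.0 M | 1.90 M (fed, over 64.0 min) | 200 mM | a stirred flask in which reagent is dosed at a steady rate over 64.0 min without added volume, worked up at 80 min | 80 min |
| alpha | 2.0 M | 1.90 M | 200 mM | a single well-mixed tank run continuously and read at steady state, 80 min in it on average |  |
| theta | 2.0 M (fed, over 64.0 min) | 1.90 M | 200 mM | a stirred flask in which substrate is dosed at a steady rate over 64.0 min without added volume, worked up at 80 min | 80 min |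
| delta | 2.0 M | 1.90 M | 200 mM | a closed flask charged with all of it at once and left for 80 min | 80 min |

- spring (time / min: product / %): 5.00: 78.5; 15.0: 94.6; 30.0: 94.6; 40.0: 96.0; 60.0: 93.9; 80.0: 96.0
- summer (time / min: product / %): 4.00: 90.0; 8.00: 94.8; 12.0: 95.3; 15.0: 95.8; 20.0: 95.3; 25.0: 93.0

(standard deviation of a reading: 1 percentage point)

- the stated concentrations are those of everything mixed, before any reaction; amounts are the same in each set-up
- the numbers in the tables scatter by 1 percentage point (one standard deviation)
- on the list of suspects stand: reagent + free catalyst -> catalyst intermediate A; substrate + catalyst intermediate A -> catalyst intermediate B; catalyst intermediate B -> free catalyst + product; 2 free catalyst <-> resting dimer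
- the feed brings no volume worth counting
- the earlier runs were made in a closed, stirred flask

1. the set-up with the highest amount of product at the outlet or at the end, in percent of the substrate put in ("none" if the first two lie within 2 percentage points) (eta / alpha / theta / delta / none)
2. amount of product at the outlet or at the end, in percent of the substrate put in, eta
3. amount of product at the outlet or at the end, in percent of the substrate put in, alpha
4. amount of product at the outlet or at the end, in percent of the substrate put in, theta
5. amount of product at the outlet or at the end, in percent of the substrate put in, delta

Reagent is charged at 1.90 M against 2.0 M of substrate, less, so it is the limiting reagent and product has a ceiling of 95.0 % of the substrate. The first spring reading, 78.5 % product at 5.00 min, leaves c(reagent) at 0.330 M. Read as first-order decay, this gives the clearing time, the span in which c(reagent) falls by a factor of e: 2.86 min. The first summer reading, with twice the catalyst, gives 1.36 min, about half of that.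

Delta starts as spring did, with c(reagent) falling at about 0.665 M min⁻¹. By 15.0 min, which is 5.24 clearing times, c(reagent) has reached about 0.01002 M, and spring reads 94.6 %. Later spring readings lie between 93.9 % and 96.0 %, with no decline beyond the scatter. Delta has 28.0 clearing times, far more than it needs, so I reckon it ends at the ceiling.

Eta doses reagent at about 0.0297 M min⁻¹ and theta doses substrate at about 0.0312 M min⁻¹, far below that opening rate. Their hold of 16.0 min is 5.60 clearing times, so I put both at the ceiling too. The clearing time was read from the opening of a closed flask, whereas tank alpha, with 80 min in it on average, stands at its outlet concentrations, so I carry no figure over to the tank and put it below the ceiling. The two highest tie within 2 percentage points.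

The forecast gives 94.8 % for eta, 91.5 % for alpha, 94.6 % for theta, 95 % for delta, and none as best: “The top three tie, so none.”

The flasks give 95.0 % in eta, 92.8 % in alpha, 95.0 % in theta and 95.0 % in delta, so the best is none.

    reagent + free catalyst → catalyst intermediate A (k = 68.3 M⁻¹ min⁻¹)
    substrate + catalyst intermediate A → catalyst intermediate B (k = 12.4 M⁻¹ min⁻¹)
    catalyst intermediate B → free catalyst + product (k = 2.33 min⁻¹)
    2 free catalyst ⇌ resting dimer, settled at all times (K = 270 M⁻¹)

In delta, half of the turnover of reagent + free catalyst stood at 2.11 min, shorter than the clearing time and far shorter than the 80 min allowed. At 80.0 min, delta held 95.0 % product, with reagent at 0 % of its charge. The neighbour with 0.47 M of reagent, reckoned with the same 28.0 clearing times, has a ceiling of 23.5 %; it gave 23.5 %, with 76.5 % of its substrate left.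

All runs are simulated for an exercise, and the scatter is random.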